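**Retrosynthetic overview**
- The target is cut at the benzylic aryl ether C–O bond and the THF C–O bond, giving (2S)-pinocembrin and a trans-epoxy butenolide. One operation makes both bonds: a boron-templated, retentive phenolysis of the oxirane, then a 5-exo oxa-Michael closure.
- The epoxy butenolide comes from (R)-5-cinnamylbutenolide by reagent-controlled epoxidation of the styrenyl alkene.
- The butenolide comes from (R)-cinnamyl oxirane and a two-carbon selanylacetate unit (epoxide opening, lactonisation, selenoxide elimination).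
- The cinnamyl oxirane comes from (R)-epichlorohydrin and (E)-styryl Grignard.
- Ring order: γ-lactone (as butenolide), then oxirane, then THF last (cis-fused); the flavanone is bought intact.

Assumption: (2S)-pinocembrin, (E)-β-bromostyrene, (phenylselanyl)acetic acid and the L-fructose-derived enantiomer of the Shi ketone are bought as such.

**Step 1**
Reactants: 1 (E)-(2-bromoethenyl)benzene; 2 (R)-epichlorohydrin
Product: 5 (2R)-2-[(2E)-3-phenylprop-2-en-1-yl]oxirane, via styrylmagnesium bromide 3 (not isolated), via chlorohydrin 4 (not isolated)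
Conditions: Mg, THF, 23→45 °C; CuI (10 mol %), 2, THF, −40→−20 °C; aq NH4Cl; crude + powdered NaOH, Et2O, 23 °C
Reagents that add atoms: none
Why: Copper-catalysed Grignard opening of the epoxide at its unsubstituted CH2 (SN2) followed by intramolecular Williamson closure of the chlorohydrin onto CH2Cl never touches the stereocentre, so (R)-2 gives (R)-5 with the E-alkene kept.

**Step 2**
Reactants: 5 (2R)-2-[(2E)-3-phenylprop-2-en-1-yl]oxirane; 6 (phenylselanyl)acetic acid
Product: 9 (5R)-3-(phenylselanyl)-5-[(2E)-3-phenylprop-2-en-1-yl]oxolan-2-one (C3 epimers), via selanylacetate dianion 7 (not isolated), via hydroxy acid 8 (not isolated)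
Conditions: LiN(iPr)2 (2.1 equiv), THF, −78→0 °C; 5, 0→23 °C; then AcOH, THF, 65 °C
Reagents that add atoms: none
Why: The carboxylate-stabilised α-selanyl carbanion opens the terminal epoxide at CH2 (SN2, stereocentre untouched) and the γ-hydroxy acid lactonises under acid, the classical epoxide-to-α-selanyl-γ-lactone homologation.

**Step 3**
Reactants: 9 (5R)-3-(phenylselanyl)-5-[(2E)-3-phenylprop-2-en-1-yl]oxolan-2-one
Product: 11 (5R)-5-[(2E)-3-phenylprop-2-en-1-yl]furan-2(5H)-one, via selenoxide 10 (not isolated)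
Conditions: NaIO4 (1.5 equiv), NaHCO3, THF/MeOH/H2O, 0→23 °C
Reagents that add atoms: none
Why: Selenide oxidation and syn-selenoxide elimination toward the only β-hydrogens (C4) give the butenolide at or below room temperature without touching C5 or the styrenyl alkene.

**Step 4**
Reactants: 11 (5R)-5-[(2E)-3-phenylprop-2-en-1-yl]furan-2(5H)-one
Product: 12 (5R)-5-{[(2S,3S)-3-phenyloxiran-2-yl]methyl}furan-2(5H)-one
Conditions: L-fructose-derived Shi ketone (30 mol %), Oxone (2KHSO5·KHSO4·K2SO4), K2CO3, Bu4NHSO4 (cat.), Na2B4O7 buffer (pH about 10.5), MeCN/dimethoxymethane/H2O, −5→0 °C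
Reagents that add atoms: potassium peroxymonosulfate, [K+].[O-]S(=O)(=O)OO
Why: Shi asymmetric epoxidation (chiral dioxirane, spiro transition state) picks the electron-rich trans-styrenyl alkene over the electron-poor butenolide, and the L-fructose-derived ketone gives the (2S,3S)-oxirane, the mirror image of the (R,R) sense established for the D-fructose ketone with trans-β-methylstyrene.

**Step 5**
Reactants: 12 (5R)-5-{[(2S,3S)-3-phenyloxiran-2-yl]methyl}furan-2(5H)-one; 13 (2S)-pinocembrin
Product: 17 (3aR,5S,6aR)-5-[(S)-{[(2S)-5-hydroxy-4-oxo-2-phenylchroman-7-yl]oxy}(phenyl)methyl]tetrahydrofuro[3,2-b]furan-2(3H)-one (CNP0152032.1), via bis-boryl pinocembrin 14 (not isolated), via ring-opened borate 15 (not isolated), via hydroxy butenolide 16 (not isolated)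
Conditions: 13 (1.1 equiv), catecholborane HBcat (2.2 equiv), PhMe, 0→23 °C (H2 off); then 12, CH2Cl2, −40→0 °C; then MeOH, CSA (10 mol %), 23 °C
Reagents that add atoms: none
Why: Proposed new method: a boron-templated, stereoretentive phenolysis of a trans-aryl epoxide coupled to oxa-Michael ring closure, in which the Lewis-acidic 7-O-B(cat) aryl borate of 14 binds the oxirane oxygen, the benzylic C–O bond ionises to a tight ion pair, and the aryloxy group on the boron ate centre collapses through a five-membered cyclic transition state onto the face the oxygen has just left (SNi, retention, so the (2S,3S)-oxirane gives the (S)-aryl ether threo to the (S)-carbinol), while the second boron, chelated between 5-O and the C4 carbonyl, masks that site and deactivates ring A against C-alkylation; methanolysis then frees the secondary hydroxyl, which adds 5-exo to the butenolide from the face of its tether (cis fusion, setting C3a as R); the closest known reactions are the syn-selective opening of cyclic aryl epoxides (indene oxide, 1,2-dihydronaphthalene oxide) by triaryl borates and the acid-promoted oxa-Michael cyclisation of hydroxyalkyl butenolides.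

**Compound list**
1 | (E)-(2-bromoethenyl)benzene ((E)-β-bromostyrene) | Br/C=C/c1ccccc1 | starting material
2 | (R)-epichlorohydrin, (2R)-2-(chloromethyl)oxirane | ClC[C@H]1CO1 | starting material
3 | (E)-styrylmagnesium bromide | Br[Mg]/C=C/c1ccccc1 | intermediate
4 | (2R,4E)-1-chloro-5-phenylpent-4-en-2-ol | ClC[C@H](O)C/C=C/c1ccccc1 | intermediate
5 | (2R)-2-[(2E)-3-phenylprop-2-en-1-yl]oxirane | C1[C@H](O1)C/C=C/c1ccccc1 | intermediate
6 | (phenylselanyl)acetic acid | OC(=O)C[Se]c1ccccc1 | starting material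
7 | dilithium (phenylselanyl)acetate dianion | [Li+].[Li+].[O-]C(=O)[CH-][Se]c1ccccc1 | intermediate
8 | (4R,6E)-4-hydroxy-7-phenyl-2-(phenylselanyl)hept-6-enoic acid (C2 epimers) | OC(=O)C([Se]c1ccccc1)C[C@H](O)C/C=C/c1ccccc1 | intermediate
9 | (5R)-3-(phenylselanyl)-5-[(2E)-3-phenylprop-2-en-1-yl]oxolan-2-one (C3 epimers) | O=C1O[C@H](C/C=C/c2ccccc2)CC1[Se]c1ccccc1 | intermediate
10 | (5R)-3-(benzeneseleninyl)-5-[(2E)-3-phenylprop-2-en-1-yl]oxolan-2-one (selenoxide) | O=C1O[C@H](C/C=C/c2ccccc2)CC1[Se](=O)c1ccccc1 | intermediate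
11 | (5R)-5-[(2E)-3-phenylprop-2-en-1-yl]furan-2(5H)-one | O=C1O[C@H](C/C=C/c2ccccc2)C=C1 | intermediate
12 | (5R)-5-{[(2S,3S)-3-phenyloxiran-2-yl]methyl}furan-2(5H)-one | O=C1O[C@H](C[C@@H]2O[C@H]2c2ccccc2)C=C1 | intermediate
13 | (2S)-pinocembrin, (2S)-5,7-dihydroxy-2-phenylchroman-4-one | O=C1C[C@@H](c2ccccc2)Oc2cc(O)cc(O)c12 | starting material
14 | (2S)-5,7-bis(1,3,2-benzodioxaborol-2-yloxy)-2-phenylchroman-4-one | O=C1C[C@@H](c2ccccc2)Oc2cc(OB3Oc4ccccc4O3)cc(OB3Oc4ccccc4O3)c12 | intermediate
15 | (5R)-5-[(2S,3S)-2-(1,3,2-benzodioxaborol-2-yloxy)-3-{[(2S)-5-(1,3,2-benzodioxaborol-2-yloxy)-4-oxo-2-phenylchroman-7-yl]oxy}-3-phenylpropyl]furan-2(5H)-one | O=C1O[C@H](C[C@H](OB2Oc3ccccc3O2)[C@@H](Oc2cc(OB3Oc4ccccc4O3)c3c(c2)O[C@H](c2ccccc2)CC3=O)c2ccccc2)C=C1 | intermediate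
16 | (5R)-5-[(2S,3S)-2-hydroxy-3-{[(2S)-5-hydroxy-4-oxo-2-phenylchroman-7-yl]oxy}-3-phenylpropyl]furan-2(5H)-one | O=C1O[C@H](C[C@H](O)[C@@H](Oc2cc(O)c3c(c2)O[C@H](c2ccccc2)CC3=O)c2ccccc2)C=C1 | intermediate
17 | (3aR,5S,6aR)-5-[(S)-{[(2S)-5-hydroxy-4-oxo-2-phenylchroman-7-yl]oxy}(phenyl)methyl]tetrahydrofuro[3,2-b]furan-2(3H)-one | O=C1C[C@H]2O[C@H]([C@@H](Oc3cc(O)c4c(c3)O[C@H](c3ccccc3)CC4=O)c3ccccc3)C[C@H]2O1 | target

**Step count and risks**
Total steps: 5. Longest linear sequence: 5 (2 → 5 → 9 → 11 → 12 → 17); pinocembrin 13 enters in the last step.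

Steps most likely to fail:

1. Step 5 (the proposed retentive phenolysis and oxa-Michael cascade). Possible failures are rotation in the benzylic ion pair (erythro ether), a hydride shift to the benzyl ketone, C-alkylation of ring A, or transfer of a catecholate oxygen. The fallback uses known chemistry only, sets out from 12 and comes back at 17. Aqueous HClO4 (5 mol %) in THF/H2O at 0 °C opens the oxirane at the benzylic carbon, mainly with inversion, to give (5R)-5-[(2S,3R)-2,3-dihydroxy-3-phenylpropyl]furan-2(5H)-one F1. CSA in CH2Cl2 closes the THF by 5-exo oxa-Michael addition to give (3aR,5S,6aR)-5-[(R)-hydroxy(phenyl)methyl]tetrahydrofuro[3,2-b]furan-2(3H)-one F2. Mitsunobu etherification of F2 with 13 (PPh3, DIAD, THF, 0→23 °C) then reacts only at the 7-OH and inverts the benzylic carbinol, giving 17.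

2. Step 4 (Shi epoxidation on the butenolide). The pH 10.5 medium may open or epimerise the butenolide at C5, and the catalyst-controlled diastereoselectivity may be lower than hoped. The fallback moves the epoxidation to a base-stable alcohol and builds the butenolide afterwards; it sets out from 5 and comes back at 12. Me3SI and n-BuLi (THF, −10→23 °C) convert 5 into (3R,5E)-6-phenylhexa-1,5-dien-3-ol F3. Shi epoxidation with the same ketone gives (2R)-1-[(2S,3S)-3-phenyloxiran-2-yl]but-3-en-2-ol F4. Acryloyl chloride and Et3N give (2R)-1-[(2S,3S)-3-phenyloxiran-2-yl]but-3-en-2-yl prop-2-enoate F5. Ring-closing metathesis with the second-generation Grubbs catalyst (CH2Cl2, 40 °C) then gives 12; the styrenyl alkene is already gone, so only the five-membered ring can close.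

3. Step 2 (dianion opening and lactonisation). The dianion may add sluggishly or lose selenium, and 6 may be hard to source. The fallback builds the lactone first and adds selenium afterwards; it sets out from 5 and comes back at 9. Diethyl malonate and NaOEt in EtOH at reflux give ethyl (5R)-2-oxo-5-[(2E)-3-phenylprop-2-en-1-yl]oxolane-3-carboxylate F6. Krapcho dealkoxycarbonylation (LiCl, wet DMSO, 150 °C) gives (5S)-5-[(2E)-3-phenylprop-2-en-1-yl]oxolan-2-one F7 (same spatial arrangement; the descriptor changes only through the priority rules). LiN(iPr)2 in THF at −78 °C followed by PhSeBr gives 9.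

**Further compounds**
F1 | step 5 | (5R)-5-[(2S,3R)-2,3-dihydroxy-3-phenylpropyl]furan-2(5H)-one | O=C1O[C@H](C[C@H](O)[C@H](O)c2ccccc2)C=C1
F2 | step 5 | (3aR,5S,6aR)-5-[(R)-hydroxy(phenyl)methyl]tetrahydrofuro[3,2-b]furan-2(3H)-one | O=C1C[C@H]2O[C@H]([C@H](O)c3ccccc3)C[C@H]2O1
F3 | step 4 | (3R,5E)-6-phenylhexa-1,5-dien-3-ol | C=C[C@H](O)C/C=C/c1ccccc1
F4 | step 4 | (2R)-1-[(2S,3S)-3-phenyloxiran-2-yl]but-3-en-2-ol | C=C[C@H](O)C[C@@H]1O[C@H]1c1ccccc1
F5 | step 4 | (2R)-1-[(2S,3S)-3-phenyloxiran-2-yl]but-3-en-2-yl prop-2-enoate | C=CC(=O)O[C@@H](C=C)C[C@@H]1O[C@H]1c1ccccc1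
F6 | step 2 | ethyl (5R)-2-oxo-5-[(2E)-3-phenylprop-2-en-1-yl]oxolane-3-carboxylate (C3 epimers) | CCOC(=O)C1C[C@@H](C/C=C/c2ccccc2)OC1=O
F7 | step 2 | (5S)-5-[(2E)-3-phenylprop-2-en-1-yl]oxolan-2-one | O=C1CC[C@@H](C/C=C/c2ccccc2)O1
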